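**Retrosynthetic overview**
1. Target 17 ← one-pot removal of three benzyl groups and the peri 5-O-methyl group from protected biflavone 16.
2. 16 ← oxidative cyclisation of 2'-hydroxychalcone 15 (ring C of unit 2, formed last) ← intermolecular Claisen–Schmidt aldol of aldehyde 11 with acetophenone 13 (key C–C bond).
3. 11 ← SNAr diaryl ether formation between 6-hydroxyflavone 9 and 4-fluorobenzaldehyde 10.
4. 9 ← unit 1 flavone (ring C formed first) by aldol of 4 with 5, I2/DMSO cyclisation, then debenzylation.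
5. 4 ← 2,6-dimethoxy-1,4-benzoquinone 1 (reduction, C-acetylation, selective O-benzylation); 13 ← phloroacetophenone 12.

Assumption: Cryptomerin B has no stereocentre and is achiral, so no enantiocontrol is needed; the only stereochemical element in the route is the E geometry of the two chalcone intermediates.

"Unit 1" is the 4'-methoxyflavone half that carries the ether at C6; "unit 2" is the apigenin half.

**Step 1**
Reactants: 1 2,6-dimethoxy-1,4-benzoquinone
Product: 2 2,6-dimethoxybenzene-1,4-diol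
Conditions: Na2S2O4 (3 equiv), EtOAc/H2O, rt, 30 min, N2; used directly
Reagents that add atoms: none
Why: Dithionite reduction of a quinone to its hydroquinone is fast and clean, and nothing else in the molecule is reducible.

**Step 2**
Reactants: 2 2,6-dimethoxybenzene-1,4-diol
Product: 3 1-(3,6-dihydroxy-2,4-dimethoxyphenyl)ethan-1-one
Conditions: AcOH, BF3·OEt2, 90 °C, 2 h; then H2O
Reagents that add atoms: acetic acid, CC(=O)O
Why: BF3-promoted Friedel–Crafts C-acetylation of the electron-rich hydroquinone can only occur at one of the two equivalent free ring positions, ortho to a hydroxyl, so a single ortho-hydroxyacetophenone results.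

**Step 3**
Reactants: 3 1-(3,6-dihydroxy-2,4-dimethoxyphenyl)ethan-1-one
Product: 4 1-[3-(benzyloxy)-6-hydroxy-2,4-dimethoxyphenyl]ethan-1-one
Conditions: BnBr (1.05 equiv), K2CO3 (1.2 equiv), acetone, reflux
Reagents that add atoms: benzyl bromide, BrCc1ccccc1
Why: In this Williamson etherification the 6-OH is hydrogen-bonded to the acetyl C=O and is poorly nucleophilic with a weak base, so the free 3-OH is benzylated selectively.

**Step 4**
Reactants: 4 1-[3-(benzyloxy)-6-hydroxy-2,4-dimethoxyphenyl]ethan-1-one; 5 4-methoxybenzaldehyde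
Product: 7 (E)-1-[3-(benzyloxy)-6-hydroxy-2,4-dimethoxyphenyl]-3-(4-methoxyphenyl)prop-2-en-1-one, via racemic aldol β-hydroxy ketone 6 (not isolated)
Conditions: KOH (50% aq.), EtOH, rt, 36 h; then 1 M HCl to pH 3
Reagents that add atoms: none
Why: In this Claisen–Schmidt crossed aldol condensation the methyl ketone enolate adds to the non-enolisable aldehyde and E1cB dehydration gives the thermodynamically favoured E-chalcone.

**Step 5**
Reactants: 7 (E)-1-[3-(benzyloxy)-6-hydroxy-2,4-dimethoxyphenyl]-3-(4-methoxyphenyl)prop-2-en-1-one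
Product: 8 6-(benzyloxy)-5,7-dimethoxy-2-(4-methoxyphenyl)-4H-chromen-4-one
Conditions: I2 (0.1 equiv), DMSO, 130 °C, 3 h; aq. Na2S2O3 work-up
Reagents that add atoms: none
Why: The I2-catalysed oxidative cyclisation of a 2'-hydroxychalcone in DMSO (oxa-Michael closure then dehydrogenation, DMSO as terminal oxidant) can close only through the single free phenol, which places the benzyloxy group at C6 unambiguously.

**Step 6**
Reactants: 8 6-(benzyloxy)-5,7-dimethoxy-2-(4-methoxyphenyl)-4H-chromen-4-one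
Product: 9 6-hydroxy-5,7-dimethoxy-2-(4-methoxyphenyl)-4H-chromen-4-one
Conditions: H2 (1 atm), 10% Pd/C, THF/MeOH, rt; stopped at full conversion
Reagents that add atoms: none
Why: Catalytic hydrogenolysis cleaves the benzyl aryl ether, while the flavone C2=C3 bond (a vinylogous ester) and the methyl ethers are inert at 1 atm and rt.

**Step 7**
Reactants: 9 6-hydroxy-5,7-dimethoxy-2-(4-methoxyphenyl)-4H-chromen-4-one; 10 4-fluorobenzaldehyde
Product: 11 4-{[5,7-dimethoxy-2-(4-methoxyphenyl)-4-oxo-4H-chromen-6-yl]oxy}benzaldehyde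
Conditions: 10 (1.5 equiv), Cs2CO3 (2 equiv), dry DMF, 100 °C, N2
Reagents that add atoms: none
Why: In this SNAr reaction the para-formyl group activates the C–F bond towards addition–elimination by the caesium 6-phenoxide, which is not conjugated to the pyranone carbonyl and stays nucleophilic, and no enolisable ketone is present to condense with the aldehyde.

**Step 8**
Reactants: 12 1-(2,4,6-trihydroxyphenyl)ethan-1-one
Product: 13 1-[2,4-bis(benzyloxy)-6-hydroxyphenyl]ethan-1-one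
Conditions: BnBr (2.1 equiv), K2CO3 (2.2 equiv), DMF, 60 °C
Reagents that add atoms: benzyl bromide, BrCc1ccccc1
Why: Williamson etherification benzylates the 4-OH and one ortho OH, while the remaining ortho OH is held in a hydrogen bond to the carbonyl and stays free for the later ring closure.

**Step 9**
Reactants: 11 4-{[5,7-dimethoxy-2-(4-methoxyphenyl)-4-oxo-4H-chromen-6-yl]oxy}benzaldehyde; 13 1-[2,4-bis(benzyloxy)-6-hydroxyphenyl]ethan-1-one
Product: 15 (E)-1-[2,4-bis(benzyloxy)-6-hydroxyphenyl]-3-(4-{[5,7-dimethoxy-2-(4-methoxyphenyl)-4-oxo-4H-chromen-6-yl]oxy}phenyl)prop-2-en-1-one, via racemic aldol β-hydroxy ketone 14 (not isolated)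
Conditions: 13 (1.1 equiv), KOH (50% aq.), EtOH/THF 2:1, 0 °C to rt, 36 h; then 1 M HCl to pH 3
Reagents that add atoms: none
Why: This Claisen–Schmidt crossed aldol condensation joins the two halves because aldehyde 11 is non-enolisable and carries no acidic C–H or free phenol, so only the enolate of 13 adds and E1cB dehydration gives the E-chalcone; the fully O-alkylated flavone of unit 1 tolerates hydroxide at rt.

**Step 10**
Reactants: 15 (E)-1-[2,4-bis(benzyloxy)-6-hydroxyphenyl]-3-(4-{[5,7-dimethoxy-2-(4-methoxyphenyl)-4-oxo-4H-chromen-6-yl]oxy}phenyl)prop-2-en-1-one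
Product: 16 6-{4-[5,7-bis(benzyloxy)-4-oxo-4H-chromen-2-yl]phenoxy}-5,7-dimethoxy-2-(4-methoxyphenyl)-4H-chromen-4-one
Conditions: I2 (0.2 equiv), DMSO, 130 °C, 3 h; aq. Na2S2O3 work-up
Reagents that add atoms: none
Why: The same I2/DMSO oxidative cyclisation of a 2'-hydroxychalcone closes ring C of unit 2 through the only free phenol, and benzyl ethers, methyl ethers, the diaryl ether and the existing flavone are stable to it.

**Step 11**
Reactants: 16 6-{4-[5,7-bis(benzyloxy)-4-oxo-4H-chromen-2-yl]phenoxy}-5,7-dimethoxy-2-(4-methoxyphenyl)-4H-chromen-4-one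
Product: 17 Cryptomerin B, 6-[4-(5,7-dihydroxy-4-oxo-4H-chromen-2-yl)phenoxy]-5-hydroxy-7-methoxy-2-(4-methoxyphenyl)-4H-chromen-4-one
Conditions: BCl3 (1 M in CH2Cl2, 10 equiv), pentamethylbenzene (10 equiv), CH2Cl2, −78 °C to rt; then H2O
Reagents that add atoms: none
Why: In this Lewis acid ether cleavage BCl3 removes benzyl aryl ethers at low temperature (pentamethylbenzene traps the benzyl cation and prevents C-benzylation of the phloroglucinol ring) and, through chelation to the C4 carbonyl, cleaves only the peri 5-OMe among the methyl ethers, leaving 7-OMe and 4'-OMe intact.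

**Compound list**
1 | 2,6-dimethoxy-1,4-benzoquinone | COC1=CC(=O)C=C(OC)C1=O | starting material
2 | 2,6-dimethoxybenzene-1,4-diol | COc1cc(O)cc(OC)c1O | intermediate
3 | 1-(3,6-dihydroxy-2,4-dimethoxyphenyl)ethan-1-one | CC(=O)c1c(O)cc(OC)c(O)c1OC | intermediate
4 | 1-[3-(benzyloxy)-6-hydroxy-2,4-dimethoxyphenyl]ethan-1-one | CC(=O)c1c(O)cc(OC)c(OCc2ccccc2)c1OC | intermediate
5 | 4-methoxybenzaldehyde | COc1ccc(C=O)cc1 | starting material
6 | racemic 1-[3-(benzyloxy)-6-hydroxy-2,4-dimethoxyphenyl]-3-hydroxy-3-(4-methoxyphenyl)propan-1-one (aldol adduct, formed in the flask) | COc1ccc(C(O)CC(=O)c2c(O)cc(OC)c(OCc3ccccc3)c2OC)cc1 | intermediate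
7 | (E)-1-[3-(benzyloxy)-6-hydroxy-2,4-dimethoxyphenyl]-3-(4-methoxyphenyl)prop-2-en-1-one | COc1ccc(/C=C/C(=O)c2c(O)cc(OC)c(OCc3ccccc3)c2OC)cc1 | intermediate
8 | 6-(benzyloxy)-5,7-dimethoxy-2-(4-methoxyphenyl)-4H-chromen-4-one | COc1ccc(-c2cc(=O)c3c(OC)c(OCc4ccccc4)c(OC)cc3o2)cc1 | intermediate
9 | 6-hydroxy-5,7-dimethoxy-2-(4-methoxyphenyl)-4H-chromen-4-one | COc1ccc(-c2cc(=O)c3c(OC)c(O)c(OC)cc3o2)cc1 | intermediate
10 | 4-fluorobenzaldehyde | O=Cc1ccc(F)cc1 | starting material
11 | 4-{[5,7-dimethoxy-2-(4-methoxyphenyl)-4-oxo-4H-chromen-6-yl]oxy}benzaldehyde | COc1ccc(-c2cc(=O)c3c(OC)c(Oc4ccc(C=O)cc4)c(OC)cc3o2)cc1 | intermediate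
12 | 1-(2,4,6-trihydroxyphenyl)ethan-1-one | CC(=O)c1c(O)cc(O)cc1O | starting material
13 | 1-[2,4-bis(benzyloxy)-6-hydroxyphenyl]ethan-1-one | CC(=O)c1c(O)cc(OCc2ccccc2)cc1OCc1ccccc1 | intermediate
14 | racemic 1-[2,4-bis(benzyloxy)-6-hydroxyphenyl]-3-hydroxy-3-(4-{[5,7-dimethoxy-2-(4-methoxyphenyl)-4-oxo-4H-chromen-6-yl]oxy}phenyl)propan-1-one (aldol adduct, formed in the flask) | COc1ccc(-c2cc(=O)c3c(OC)c(Oc4ccc(C(O)CC(=O)c5c(O)cc(OCc6ccccc6)cc5OCc5ccccc5)cc4)c(OC)cc3o2)cc1 | intermediate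
15 | (E)-1-[2,4-bis(benzyloxy)-6-hydroxyphenyl]-3-(4-{[5,7-dimethoxy-2-(4-methoxyphenyl)-4-oxo-4H-chromen-6-yl]oxy}phenyl)prop-2-en-1-one | COc1ccc(-c2cc(=O)c3c(OC)c(Oc4ccc(/C=C/C(=O)c5c(O)cc(OCc6ccccc6)cc5OCc5ccccc5)cc4)c(OC)cc3o2)cc1 | intermediate
16 | 6-{4-[5,7-bis(benzyloxy)-4-oxo-4H-chromen-2-yl]phenoxy}-5,7-dimethoxy-2-(4-methoxyphenyl)-4H-chromen-4-one | COc1ccc(-c2cc(=O)c3c(OC)c(Oc4ccc(-c5cc(=O)c6c(OCc7ccccc7)cc(OCc7ccccc7)cc6o5)cc4)c(OC)cc3o2)cc1 | intermediate
17 | Cryptomerin B, 6-[4-(5,7-dihydroxy-4-oxo-4H-chromen-2-yl)phenoxy]-5-hydroxy-7-methoxy-2-(4-methoxyphenyl)-4H-chromen-4-one | COc1ccc(-c2cc(=O)c3c(O)c(Oc4ccc(-c5cc(=O)c6c(O)cc(O)cc6o5)cc4)c(OC)cc3o2)cc1 | target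

**Step count**
Total: 11 steps. Longest linear sequence: 10 steps (1 → 17 through steps 1–7, 9, 10 and 11); step 8 is a one-step side branch.

**Three steps most likely to fail, with fallbacks**

Step 7 (SNAr on a phenol flanked by two methoxy groups; it may be slow or incomplete). The fallback sets out from 9. A copper-catalysed Ullmann-type etherification with commercial 2-(4-bromophenyl)-1,3-dioxolane (CuI 10 mol %, picolinic acid 20 mol %, K3PO4, DMSO, 90 °C), a ligand system suited to hindered phenols, gives the acetal 6-[4-(1,3-dioxolan-2-yl)phenoxy]-5,7-dimethoxy-2-(4-methoxyphenyl)-4H-chromen-4-one F1. Hydrolysis with 1 M HCl in THF at rt then unmasks the aldehyde and comes back to the route at 11.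

Step 9 (hydroxide-mediated aldol in the presence of the unit 1 flavone; risks are low solubility and attack of hydroxide on the pyranone). The fallback sets out from 11 and keeps an intermolecular condensation of the same two halves, but with a non-nucleophilic base. Oxidation with NaClO2, NaH2PO4 and 2-methyl-2-butene in t-BuOH/THF/H2O gives 4-{[5,7-dimethoxy-2-(4-methoxyphenyl)-4-oxo-4H-chromen-6-yl]oxy}benzoic acid F2. SOCl2 with catalytic DMF in toluene at 60 °C gives 4-{[5,7-dimethoxy-2-(4-methoxyphenyl)-4-oxo-4H-chromen-6-yl]oxy}benzoyl chloride F3. Intermolecular Claisen-type C-acylation of the lithium phenoxide-enolate of 13 (LiN(SiMe3)2, 3.2 equiv, THF, −78 °C) with F3 gives the 1,3-diketone 1-[2,4-bis(benzyloxy)-6-hydroxyphenyl]-3-(4-{[5,7-dimethoxy-2-(4-methoxyphenyl)-4-oxo-4H-chromen-6-yl]oxy}phenyl)propane-1,3-dione F4. Cyclodehydration with catalytic p-TsOH in toluene at reflux comes back to the route at 16, bypassing 15 and step 10.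

Step 11 (one-pot triple debenzylation plus selective peri demethylation; risks are incomplete 5-O-demethylation or C-benzylation). The fallback sets out from 16 and separates the two events. Hydrogenolysis (H2, 10% Pd/C, THF/MeOH, rt) removes the three benzyl groups to give 6-[4-(5,7-dihydroxy-4-oxo-4H-chromen-2-yl)phenoxy]-5,7-dimethoxy-2-(4-methoxyphenyl)-4H-chromen-4-one F5. Chelation-controlled mono-demethylation of the peri 5-OMe with AlCl3 in MeCN at 60 °C, followed by dilute HCl work-up, arrives at 17.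

**Further compounds**
F1 | step 7 | 6-[4-(1,3-dioxolan-2-yl)phenoxy]-5,7-dimethoxy-2-(4-methoxyphenyl)-4H-chromen-4-one | COc1ccc(-c2cc(=O)c3c(OC)c(Oc4ccc(C5OCCO5)cc4)c(OC)cc3o2)cc1
F2 | step 9 | 4-{[5,7-dimethoxy-2-(4-methoxyphenyl)-4-oxo-4H-chromen-6-yl]oxy}benzoic acid | COc1ccc(-c2cc(=O)c3c(OC)c(Oc4ccc(C(=O)O)cc4)c(OC)cc3o2)cc1
F3 | step 9 | 4-{[5,7-dimethoxy-2-(4-methoxyphenyl)-4-oxo-4H-chromen-6-yl]oxy}benzoyl chloride | COc1ccc(-c2cc(=O)c3c(OC)c(Oc4ccc(C(=O)Cl)cc4)c(OC)cc3o2)cc1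
F4 | step 9 | 1-[2,4-bis(benzyloxy)-6-hydroxyphenyl]-3-(4-{[5,7-dimethoxy-2-(4-methoxyphenyl)-4-oxo-4H-chromen-6-yl]oxy}phenyl)propane-1,3-dione | COc1ccc(-c2cc(=O)c3c(OC)c(Oc4ccc(C(=O)CC(=O)c5c(O)cc(OCc6ccccc6)cc5OCc5ccccc5)cc4)c(OC)cc3o2)cc1
F5 | step 11 | 6-[4-(5,7-dihydroxy-4-oxo-4H-chromen-2-yl)phenoxy]-5,7-dimethoxy-2-(4-methoxyphenyl)-4H-chromen-4-one | COc1ccc(-c2cc(=O)c3c(OC)c(Oc4ccc(-c5cc(=O)c6c(O)cc(O)cc6o5)cc4)c(OC)cc3o2)cc1
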